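The flavone is disconnected at O1–C8a. In ring A the three oxygens (O1, O on C5, O on C7) sit 1,3 to one another, and each is conjugated, ortho or para, with the C4 carbonyl. Both ortho oxygens can therefore enter by fluoride displacement on a symmetric 2,6-difluoro-4-methoxyphenyl ketone. In one operation the key step lets the distal enolate oxygen of a 1,3-diketone expel one fluoride. This forms O1–C8a, closes pyranone ring C and leaves fluorine as a placeholder at C5. The precursor links the difluoroaryl ketone through one CH2 to the 4-benzyloxy-2,3,5-trimethoxybenzoyl unit (ring B). Benzyloxide then replaces the C5 fluorine, and a single hydrogenolysis frees both phenols.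

Key step: step 6

Remark: the target has no stereocentre, flavone numbering (O1 to C8a, C1' to C6') is used for ring atoms, and 1,3-diketones are drawn as diketo tautomers although they should exist largely as enols.

Step 1
Reactants: 1 methyl syringate (methyl 4-hydroxy-3,5-dimethoxybenzoate); 2 benzyl bromide
Product: 3 methyl 4-(benzyloxy)-3,5-dimethoxybenzoate
Conditions: K2CO3, DMF, 60 °C
Reagents that add atoms: none
Why: Williamson ether synthesis on the phenoxide of 1, placed first so that the electron-rich phenol is not oxidised during bromination and the ring stays neutral in the copper step.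

Step 2
Reactants: 3 methyl 4-(benzyloxy)-3,5-dimethoxybenzoate
Product: 4 methyl 4-(benzyloxy)-2-bromo-3,5-dimethoxybenzoate
Conditions: NBS (1.05 equiv), MeCN, rt, dark
Reagents that add atoms: N-bromosuccinimide, O=C1CCC(=O)N1Br
Why: Electrophilic aromatic bromination, in which the two equivalent free positions are each ortho to one methoxy group and para to the other, so one equivalent of NBS under ionic conditions should give the monobromide and leave the unactivated benzyl ring and the benzylic CH2 alone.

Step 3
Reactants: 4 methyl 4-(benzyloxy)-2-bromo-3,5-dimethoxybenzoate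
Product: 6 4-(benzyloxy)-2,3,5-trimethoxybenzoic acid, via methyl ester 5 (not isolated)
Conditions: NaOMe (5 equiv, in MeOH), CuBr (15 mol%), DMF, 105 °C; then aq NaOH, 60 °C; then aq HCl to pH 2
Reagents that add atoms: sodium methoxide, [Na+].[O-]C; sodium hydroxide, [Na+].[OH-]
Why: Ullmann-type copper-catalysed methoxylation of an aryl bromide, helped by the ortho carboxyl group, followed by saponification in the same pot so that the ester and any acid already formed under the methoxide conditions converge on one product.

Step 4
Reactants: 7 3,5-difluoroanisole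
Product: 9 1-(2,6-difluoro-4-methoxyphenyl)ethanone, via aryllithium 8 (not isolated)
Conditions: n-BuLi, THF, −78 °C; then MeC(O)N(OMe)Me, −78 → 0 °C; aq HCl quench
Reagents that add atoms: N-methoxy-N-methylacetamide, CC(=O)N(C)OC; n-butyllithium, [Li]CCCC (lithium of 8 only)
Why: Directed ortho-lithiation at the most acidic C–H, the one flanked by both fluorines, followed by Weinreb ketone synthesis, with the low temperature holding back loss of LiF to an aryne and the amide preventing over-addition.

Step 5
Reactants: 6 4-(benzyloxy)-2,3,5-trimethoxybenzoic acid; 9 1-(2,6-difluoro-4-methoxyphenyl)ethanone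
Product: 12 1-[4-(benzyloxy)-2,3,5-trimethoxyphenyl]-3-(2,6-difluoro-4-methoxyphenyl)propane-1,3-dione, via acid chloride 10 (not isolated), via lithium enolate 11 (not isolated)
Conditions: 6, (COCl)2, cat. DMF, CH2Cl2, 0 °C → rt, concentrate; separately 9 (2 equiv), LiN(SiMe3)2 (2.05 equiv), THF, −78 °C; add 10 (1 equiv), −78 → 0 °C; aq HCl; surplus 9 recovered
Reagents that add atoms: oxalyl chloride, O=C(Cl)C(=O)Cl (chlorine of 10 only); lithium hexamethyldisilazide, [Li+].C[Si](C)(C)[N-][Si](C)(C)C (lithium of 11 only)
Why: Claisen-type C-acylation of a preformed lithium ketone enolate with an aroyl chloride, in which the second equivalent of enolate deprotonates the more acidic diketone and returns any enol ester to the C-acyl product, and in which, unlike an ester condensation on this sluggish electron-rich benzoate, no alkoxide is released that could attack the C–F carbons.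

Step 6
Reactants: 12 1-[4-(benzyloxy)-2,3,5-trimethoxyphenyl]-3-(2,6-difluoro-4-methoxyphenyl)propane-1,3-dione
Product: 13 2-[4-(benzyloxy)-2,3,5-trimethoxyphenyl]-5-fluoro-7-methoxy-4H-chromen-4-one
Conditions: K2CO3 (2 equiv), dry DMSO, 70 °C
Reagents that add atoms: none
Why: Intramolecular SNAr by addition–elimination, in which carbonate deprotonates 12, the enolate oxygen on the carbon bearing ring B adds to the C–F carbon that becomes C8a, the charge of the Meisenheimer adduct runs through C4a into the C4 carbonyl, and fluoride leaves. The closest known reaction type is the base-mediated cyclisation of 1-(2-fluoroaryl)-1,3-diketones to chromones and flavones. Ring C closes as a six-membered ring in a formally 6-endo-trig mode, because the C4a=C8a π bond that takes up the electrons lies inside the new ring, as in the oxa-Michael closure of 2'-hydroxychalcones. No stereocentre is formed. Site selectivity rests on the substrate: the two fluorines are equivalent by symmetry, attack through C3 or through the C4 oxygen would need a four-membered ring, and closure of the C4 oxygen onto C2' of ring B would have to expel methoxide from a carbon that has donors ortho and para to it. The methoxy group is meta to both C–F carbons and feeds no electron density into them, potassium in DMSO loosens the chelated U-shaped enolate so that it can rotate about C3–C4 into the reactive geometry, and an amine-free solvent protects the surviving C5 fluorine.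

Step 7
Reactants: 13 2-[4-(benzyloxy)-2,3,5-trimethoxyphenyl]-5-fluoro-7-methoxy-4H-chromen-4-one
Product: 14 5-(benzyloxy)-2-[4-(benzyloxy)-2,3,5-trimethoxyphenyl]-7-methoxy-4H-chromen-4-one
Conditions: BnOH (1.3 equiv), NaH (1.2 equiv), dry THF, 0 °C; then 13, 0 → 45 °C
Reagents that add atoms: benzyl alcohol, OCc1ccccc1
Why: Intermolecular SNAr, favoured because C5–F is ortho to C4a and so conjugated with the C4 carbonyl, both donors of ring A (O1 and the 7-methoxy group) are meta to C5, fluoride is by far the best leaving group present, and under anhydrous conditions any alkoxide addition at C2 is reversible.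

Step 8
Reactants: 14 5-(benzyloxy)-2-[4-(benzyloxy)-2,3,5-trimethoxyphenyl]-7-methoxy-4H-chromen-4-one
Product: 15 5-hydroxy-2-(4-hydroxy-2,3,5-trimethoxyphenyl)-7-methoxy-4H-chromen-4-one (target)
Conditions: H2 (1 atm), 10% Pd/C, EtOAc/MeOH, rt, stopped when 14 is consumed
Reagents that add atoms: none
Why: Catalytic hydrogenolysis cleaves both aryl benzyl ethers in one operation, while at atmospheric pressure and room temperature the conjugated C2=C3 bond and the four methyl ethers are expected to survive.

Compound list
1 | methyl syringate (methyl 4-hydroxy-3,5-dimethoxybenzoate) | COC(=O)c1cc(OC)c(O)c(OC)c1 | starting material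
2 | benzyl bromide | BrCc1ccccc1 | starting material
3 | methyl 4-(benzyloxy)-3,5-dimethoxybenzoate | COC(=O)c1cc(OC)c(OCc2ccccc2)c(OC)c1 | intermediate
4 | methyl 4-(benzyloxy)-2-bromo-3,5-dimethoxybenzoate | COC(=O)c1cc(OC)c(OCc2ccccc2)c(OC)c1Br | intermediate
5 | methyl 4-(benzyloxy)-2,3,5-trimethoxybenzoate (not isolated) | COC(=O)c1cc(OC)c(OCc2ccccc2)c(OC)c1OC | intermediate
6 | 4-(benzyloxy)-2,3,5-trimethoxybenzoic acid | OC(=O)c1cc(OC)c(OCc2ccccc2)c(OC)c1OC | intermediate
7 | 3,5-difluoroanisole | COc1cc(F)cc(F)c1 | starting material
8 | (2,6-difluoro-4-methoxyphenyl)lithium (not isolated) | [Li]c1c(F)cc(OC)cc1F | intermediate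
9 | 1-(2,6-difluoro-4-methoxyphenyl)ethanone | CC(=O)c1c(F)cc(OC)cc1F | intermediate
10 | 4-(benzyloxy)-2,3,5-trimethoxybenzoyl chloride (not isolated) | ClC(=O)c1cc(OC)c(OCc2ccccc2)c(OC)c1OC | intermediate
11 | lithium 1-(2,6-difluoro-4-methoxyphenyl)ethen-1-olate (not isolated) | C=C([O-])c1c(F)cc(OC)cc1F.[Li+] | intermediate
12 | 1-[4-(benzyloxy)-2,3,5-trimethoxyphenyl]-3-(2,6-difluoro-4-methoxyphenyl)propane-1,3-dione | COc1cc(F)c(C(=O)CC(=O)c2cc(OC)c(OCc3ccccc3)c(OC)c2OC)c(F)c1 | intermediate
13 | 2-[4-(benzyloxy)-2,3,5-trimethoxyphenyl]-5-fluoro-7-methoxy-4H-chromen-4-one | COc1cc(F)c2c(=O)cc(-c3cc(OC)c(OCc4ccccc4)c(OC)c3OC)oc2c1 | intermediate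
14 | 5-(benzyloxy)-2-[4-(benzyloxy)-2,3,5-trimethoxyphenyl]-7-methoxy-4H-chromen-4-one | COc1cc(OCc5ccccc5)c2c(=O)cc(-c3cc(OC)c(OCc4ccccc4)c(OC)c3OC)oc2c1 | intermediate
15 | 5-hydroxy-2-(4-hydroxy-2,3,5-trimethoxyphenyl)-7-methoxy-4H-chromen-4-one | COc1cc(O)c2c(=O)cc(-c3cc(OC)c(O)c(OC)c3OC)oc2c1 | target

Total step count: 8
Longest linear sequence: 7 (steps 1, 2, 3, 5, 6, 7, 8)

Steps most likely to fail

**Step 6 (key step).**
- The para methoxy group weakens the pull of the ketone, so fluoride displacement may be slow. Retro-Claisen cleavage of the diketone by adventitious hydroxide could then overtake ring closure.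
- The fallback forms O1–C2 instead of O1–C8a by classical cyclodehydration.
- It sets out from 9. KOH in aqueous DMSO at about 70 °C should replace one fluoride, and the phenoxide formed shuts down a second displacement. This gives 1-(2-fluoro-6-hydroxy-4-methoxyphenyl)ethanone F1.
- The dianion of F1, made with LiN(SiMe3)2 (3 equiv) in THF at −78 °C, is C-acylated with 10. This gives 1-[4-(benzyloxy)-2,3,5-trimethoxyphenyl]-3-(2-fluoro-6-hydroxy-4-methoxyphenyl)propane-1,3-dione F2.
- Catalytic p-TsOH in hot toluene then closes ring C with loss of water, and the route is rejoined at 13.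

**Step 7.**
- The alkoxide may add at C2, opening ring C and leading to cleavage. The exchange may also be sluggish, because the chromone carbonyl is a vinylogous ester and activates less than a plain aryl ketone.
- The fallback makes the C5–O bond before ring C exists.
- It sets out from 9. One equivalent of preformed sodium benzyloxide in THF should give 1-[2-(benzyloxy)-6-fluoro-4-methoxyphenyl]ethanone F3.
- Enolisation of F3 with LiN(SiMe3)2 and acylation with 10, as in step 5, gives 1-[2-(benzyloxy)-6-fluoro-4-methoxyphenyl]-3-[4-(benzyloxy)-2,3,5-trimethoxyphenyl]propane-1,3-dione F4.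
- K2CO3 in DMSO then closes ring C on the only remaining fluoride, and the route is rejoined at 14.

**Step 5.**
- The enolate may undergo O-acylation or double acylation, and proton exchange between enolate and product may stall conversion.
- The fallback is aldol addition followed by oxidation, so the C–C bond is made on an aldehyde, where only carbon attack of the enolate leads to a stable adduct.
- It sets out from 10 and 11. LiAlH(OtBu)3 in THF at −78 °C reduces 10 to 4-(benzyloxy)-2,3,5-trimethoxybenzaldehyde F5.
- Addition of F5 to enolate 11 at −78 °C gives racemic 3-[4-(benzyloxy)-2,3,5-trimethoxyphenyl]-1-(2,6-difluoro-4-methoxyphenyl)-3-hydroxypropan-1-one F6.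
- o-Iodoxybenzoic acid in hot EtOAc oxidises the carbinol, which erases the stereocentre, and the route is rejoined at 12.

Further compounds
F1 | step 6 | 1-(2-fluoro-6-hydroxy-4-methoxyphenyl)ethanone | CC(=O)c1c(O)cc(OC)cc1F
F2 | step 6 | 1-[4-(benzyloxy)-2,3,5-trimethoxyphenyl]-3-(2-fluoro-6-hydroxy-4-methoxyphenyl)propane-1,3-dione | COc1cc(O)c(C(=O)CC(=O)c2cc(OC)c(OCc3ccccc3)c(OC)c2OC)c(F)c1
F3 | step 7 | 1-[2-(benzyloxy)-6-fluoro-4-methoxyphenyl]ethanone | CC(=O)c1c(F)cc(OC)cc1OCc2ccccc2
F4 | step 7 | 1-[2-(benzyloxy)-6-fluoro-4-methoxyphenyl]-3-[4-(benzyloxy)-2,3,5-trimethoxyphenyl]propane-1,3-dione | COc1cc(F)c(C(=O)CC(=O)c2cc(OC)c(OCc3ccccc3)c(OC)c2OC)c(OCc4ccccc4)c1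
F5 | step 5 | 4-(benzyloxy)-2,3,5-trimethoxybenzaldehyde | O=Cc1cc(OC)c(OCc2ccccc2)c(OC)c1OC
F6 | step 5 | 3-[4-(benzyloxy)-2,3,5-trimethoxyphenyl]-1-(2,6-difluoro-4-methoxyphenyl)-3-hydroxypropan-1-one (racemic) | COc1cc(F)c(C(=O)CC(O)c2cc(OC)c(OCc3ccccc3)c(OC)c2OC)c(F)c1
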